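All runs come from a simulation for substances that don't exist.

Late in the dusk and noon runs the target falls while the other capture product climbs, and the two recipes differ in the charge of second nucleophile. At 1.33 min they hold much the same target, 34% and 30%, yet at 20.0 min dusk holds 58% and noon 14%.

Take the rise of the other capture product per minute around 15.0 min, divide it by the target standing then, and multiply by c(first nucleophile)/c(second nucleophile), each being its charge less the product that used it. Noon reads 0.259 min⁻¹, the drain constant, and dusk reads 0.263 min⁻¹. So one constant, read off scattered readings, describes both runs, with the drain in proportion to c(second nucleophile)/c(first nucleophile).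

At that moment c(second nucleophile)/c(first nucleophile) stands at 0.0982 in dusk and 0.459 in noon. The target's drain half-life is therefore 27.2 min in dusk and 5.82 min in noon, and noon ends lower because its drain is faster.

| setting | dusk | noon | flask |
|---|---|---|---|
| substrate | 0.050 M | 0.050 M | 0.050 M |
| first nucleophile | 5 equiv | 5 equiv | 5.00 equiv |
| second nucleophile | 0.75 equiv | 3 equiv | 1.50 equiv |
| remark | run made earlier | run made earlier |  |
| time |  |  | 25 min |

| run | time / min | other capture product / % | target / % |
|---|---|---|---|
| dusk | 1.33 | 2 | 34 |
| dusk | 4.00 | 11 | 59 |
| dusk | 8.00 | 20 | 71 |
| dusk | 10.0 | 24 | 70 |
| dusk | 15.0 | 32 | 62 |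
| dusk | 20.0 | 40 | 58 |
| noon | 1.33 | 7 | 30 |
| noon | 4.00 | 28 | 46 |
| noon | 8.00 | 55 | 40 |
| noon | 10.0 | 62 | 34 |
| noon | 15.0 | 80 | 21 |
| noon | 20.0 | 87 | 14 |

(each reading ± 1.5 percentage points)

- the analysis behind the earlier runs scatters by 1.5 percentage points, standard deviation

* ratio of other capture product to target at 8.0 s
* ratio of other capture product to target at 2.0 min
* ratio of other capture product to target at 25 min

For the new flask, the 74.0% of both products at 4.00 min in noon means a mean wait of 2.97 min before substrate is captured. That is shorter than the flask's drain half-life at its charges, 8.91 min. As a rough step of this reckoning, and not as a state of the flask, the charge is entered as target at that moment. Integrating the drain with c(first nucleophile) held at its charge and second nucleophile consumed gives a late ratio of 2.31.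

The forecast differs from this: 0.092, 0.19 and 2.6, on the ground that “The target later drains into the other product, so capture by the first nucleophile is reversible”.

    substrate → intermediate (k = 0.00610 s⁻¹)
    first nucleophile + intermediate ⇌ target (K = 65.0 M⁻¹, k = 1.20 M⁻¹ s⁻¹)
    second nucleophile + intermediate → other capture product (k = 0.290 M⁻¹ s⁻¹)

The flask gives 0.0769, 0.168 and 2.61, so the forecast stands high at the earliest time and the drain reckoning low at the latest. At 25 min the exchange between target and intermediate in the flask relaxes with a half-life of 2.29 s, far shorter than the run, and the intermediate holds 1.71% against 27.2% of target. From its end state the drain constant gives the flask a drain half-life of 16.0 min. The neighbouring flask with 0.380 equiv of second nucleophile gets 92.9 min and ends with 69.5% of target.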